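## Retrosynthetic overview

1. Arecatannin B1 (10) ⇐ one global hydrogenolysis of 9 (twelve benzyl ethers, two C8 bromine caps).
2. 9 ⇐ both interflavan bonds in one flask, each made as proanthocyanidins are thought to arise in the plant (ring A quinone methide / flavan-4-yl cation of one unit captured by ring A of the next): C4(top)–C8(middle) first, then C4(middle)–C6(bottom). Bromine caps at C8 of the top and bottom units fix the regiochemistry and stop the chain.
3. Extension unit 3 ⇐ C4–H oxidation of tetra-O-benzylepicatechin 2 ⇐ (−)-epicatechin 1; starter unit 6 ⇐ C8 bromination of tetra-O-benzylcatechin 5 ⇐ (+)-catechin 4.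
4. Ring order: no ring is closed in the route. All nine rings (rings A, B, C of the three units) and six of the eight stereocentres come intact from 1 and 4; the two C4 centres are set in step 5.

Assumption: the SMILES is read as epicatechin-(4β→8)-epicatechin-(4β→6)-catechin (2R,3R with a 4β bond in both upper units, 2R,3S in the lower unit), and enantiopure (−)-epicatechin and (+)-catechin are taken as purchasable bulk natural products.

## Route

Step 1
Reactants: 1 (−)-epicatechin
Product: 2 5,7,3',4'-tetra-O-benzyl-(−)-epicatechin (3-OH free)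
Conditions: BnBr (4.4 equiv), K2CO3 (5 equiv), DMF, 0 °C → rt
Reagents that add atoms: benzyl bromide, BrCc1ccccc1
Why: Williamson ether synthesis: K2CO3 deprotonates only the four phenols (pKa about 9–10), which are O-benzylated by SN2 while the aliphatic 3-OH stays free; no stereocentre is involved, and the low temperature limits C-benzylation and base-induced C2 epimerisation.

Step 2
Reactants: 2 5,7,3',4'-tetra-O-benzyl-(−)-epicatechin
Product: 3 (2R,3R,4S)-4-(2-ethoxyethoxy)-5,7,3',4'-tetra-O-benzylepicatechin (4β-alkoxy; trans to the 3-OH)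
Conditions: DDQ (1.5 equiv), EtOCH2CH2OH (5 equiv), CH2Cl2, rt
Reagents that add atoms: 2-ethoxyethanol, OCCOCC
Why: DDQ benzylic C–H oxidation (hydride abstraction): C4–H is activated by the trioxygenated ring A, DDQ gives the flavan-4-yl cation (ring A para-quinone methide) and the alcohol adds to the face opposite the 2-aryl and 3-OH groups (4β); this centre is only a leaving-group site and is erased on ionisation in step 5.

Step 3
Reactants: 4 (+)-catechin
Product: 5 5,7,3',4'-tetra-O-benzyl-(+)-catechin (3-OH free)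
Conditions: BnBr (4.4 equiv), K2CO3 (5 equiv), DMF, 0 °C → rt
Reagents that add atoms: benzyl bromide, BrCc1ccccc1
Why: Williamson ether synthesis, selective for the four phenols over the 3-OH exactly as in step 1; no stereocentre is involved.

Step 4
Reactants: 5 5,7,3',4'-tetra-O-benzyl-(+)-catechin
Product: 6 8-bromo-5,7,3',4'-tetra-O-benzyl-(+)-catechin
Conditions: NBS (1.0 equiv), CH2Cl2, −78 °C → rt
Reagents that add atoms: N-bromosuccinimide, O=C1CCC(=O)N1Br
Why: Electrophilic aromatic bromination: of the two free ring A positions, C8 (between 7-OBn and the ring oxygen) is more accessible than C6 (between two OBn groups), so one equivalent of NBS gives the 8-bromide, which blocks C8 for step 5; no stereocentre is touched.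

Step 5
Reactants: 3 (2R,3R,4S)-4-(2-ethoxyethoxy)-5,7,3',4'-tetra-O-benzylepicatechin (two portions: 1.0 equiv, then 0.7 equiv); 6 8-bromo-5,7,3',4'-tetra-O-benzyl-(+)-catechin (6 equiv, excess recovered)
Product: 9 [8-bromo-tetra-O-benzylepicatechin]-(4β→8)-[tetra-O-benzylepicatechin]-(4β→6)-[8-bromo-tetra-O-benzylcatechin] (three 3-OH free), via C8-brominated monomeric electrophile 7 (not isolated), via bromo-capped dimeric electrophile 8 (not isolated)
Conditions: first portion of 3, NBS (1.0 equiv), CH2Cl2, −78 → 0 °C; then Zn(OTf)2 (0.2 equiv), rt, second portion of 3 added over 2 h; then 6, Yb(OTf)3 (1.0 equiv), rt → 40 °C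
Reagents that add atoms: N-bromosuccinimide, O=C1CCC(=O)N1Br
Why: Proposed new method: a one-flask chain assembly in which every C–C bond is made by the same event, Lewis-acid ionisation of a 4-alkoxy group to the ring-A-stabilised flavan-4-yl cation (para-quinone methide) and its Friedel–Crafts capture by the next ring A; NBS first turns one portion of 3 into 7, which can act only as an electrophile, so that slowly added 3 is taken at its free C8 (the most nucleophilic site present) to give 8, which has no free C8 left and is therefore captured at the hindered C6 of the large excess of 6 (O-trapped adducts are themselves 4-alkoxy electrophiles and re-ionise, so material funnels to the irreversible C-arylation); both cations are attacked on the face opposite the 2-aryl and 3-OH groups, giving 4β (3,4-trans) at both new stereocentres; closest known reaction type: Lewis-acid-promoted coupling and controlled self-condensation of benzylated 4-(2-ethoxyethoxy)flavan-3-ols, with C8 bromine as a chain-stopping cap.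

Step 6
Reactants: 9 [8-bromo-tetra-O-benzylepicatechin]-(4β→8)-[tetra-O-benzylepicatechin]-(4β→6)-[8-bromo-tetra-O-benzylcatechin]
Product: 10 arecatannin B1
Conditions: H2 (1 atm), Pd(OH)2/C, Et3N (3 equiv), THF/MeOH/H2O, rt; then Sephadex LH-20
Reagents that add atoms: none
Why: Heterogeneous catalytic hydrogenolysis: Pd(OH)2/C cleaves the twelve benzylic C–O bonds and both aryl C–Br bonds in one operation while Et3N takes up HBr so that the acid-labile interflavan bonds survive; no stereocentre is affected.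

## Compound list

1 | (−)-epicatechin, (2R,3R)-2-(3,4-dihydroxyphenyl)chromane-3,5,7-triol | Oc1cc(O)c2c(c1)O[C@H](c1ccc(O)c(O)c1)[C@H](O)C2 | starting material

2 | 5,7,3',4'-tetra-O-benzyl-(−)-epicatechin, (2R,3R), 3-OH free | c1(OCc9ccccc9)cc(OCc9ccccc9)c2c(c1)O[C@H](c3ccc(OCc9ccccc9)c(OCc9ccccc9)c3)[C@H](O)C2 | intermediate

3 | (2R,3R,4S)-4-(2-ethoxyethoxy)-5,7,3',4'-tetra-O-benzylepicatechin, 4β-alkoxy trans to the 3-OH | c1(OCc9ccccc9)cc(OCc9ccccc9)c2c(c1)O[C@H](c3ccc(OCc9ccccc9)c(OCc9ccccc9)c3)[C@H](O)[C@H]2OCCOCC | intermediate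

4 | (+)-catechin, (2R,3S)-2-(3,4-dihydroxyphenyl)chromane-3,5,7-triol | Oc1cc(O)c2c(c1)O[C@H](c1ccc(O)c(O)c1)[C@@H](O)C2 | starting material

5 | 5,7,3',4'-tetra-O-benzyl-(+)-catechin, (2R,3S), 3-OH free | c1(OCc9ccccc9)cc(OCc9ccccc9)c2c(c1)O[C@H](c3ccc(OCc9ccccc9)c(OCc9ccccc9)c3)[C@@H](O)C2 | intermediate

6 | 8-bromo-5,7,3',4'-tetra-O-benzyl-(+)-catechin | c1(OCc9ccccc9)cc(OCc9ccccc9)c2c(c1Br)O[C@H](c3ccc(OCc9ccccc9)c(OCc9ccccc9)c3)[C@@H](O)C2 | intermediate

7 | 8-bromo-4β-(2-ethoxyethoxy)-5,7,3',4'-tetra-O-benzylepicatechin, (2R,3R,4S), formed in the flask in step 5 | c1(OCc9ccccc9)cc(OCc9ccccc9)c2c(c1Br)O[C@H](c3ccc(OCc9ccccc9)c(OCc9ccccc9)c3)[C@H](O)[C@H]2OCCOCC | intermediate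

8 | [8-bromo-tetra-O-benzylepicatechin]-(4β→8)-[4β-(2-ethoxyethoxy)-tetra-O-benzylepicatechin], both 3-OH free, formed in the flask in step 5 | c1(OCc9ccccc9)cc(OCc9ccccc9)c2c(c1Br)O[C@H](c3ccc(OCc9ccccc9)c(OCc9ccccc9)c3)[C@H](O)[C@H]2c1c(OCc9ccccc9)cc(OCc9ccccc9)c2c1O[C@H](c3ccc(OCc9ccccc9)c(OCc9ccccc9)c3)[C@H](O)[C@H]2OCCOCC | intermediate

9 | [8-bromo-tetra-O-benzylepicatechin]-(4β→8)-[tetra-O-benzylepicatechin]-(4β→6)-[8-bromo-tetra-O-benzylcatechin], three 3-OH free | c1(OCc9ccccc9)cc(OCc9ccccc9)c2c(c1Br)O[C@H](c3ccc(OCc9ccccc9)c(OCc9ccccc9)c3)[C@H](O)[C@H]2c1c(OCc9ccccc9)cc(OCc9ccccc9)c2c1O[C@H](c3ccc(OCc9ccccc9)c(OCc9ccccc9)c3)[C@H](O)[C@H]2c1c(OCc9ccccc9)c(Br)c2c(c1OCc9ccccc9)C[C@H](O)[C@@H](c3ccc(OCc9ccccc9)c(OCc9ccccc9)c3)O2 | intermediate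

10 | arecatannin B1, epicatechin-(4β→8)-epicatechin-(4β→6)-catechin | Oc1cc(O)c2c(c1)O[C@H](c1ccc(O)c(O)c1)[C@H](O)[C@H]2c1c(O)cc(O)c2c1O[C@H](c1ccc(O)c(O)c1)[C@H](O)[C@H]2c1c(O)cc2c(c1O)C[C@H](O)[C@@H](c1ccc(O)c(O)c1)O2 | target

## Step count and risks

Total step count: 6. Longest linear sequence: 4 steps (1 → 2 → 3 → 9 → 10; the catechin branch 4 → 5 → 6 → 9 → 10 is equally long).

**Step 5 (most likely to fail).** Chain length is statistical: by a Poisson estimate, roughly one third of the bromo-capped chains carry exactly one middle unit. The capture at C6 of 6 is slow and competes with the equally hindered C6 positions of the chains, so 9 must be separated by size-exclusion chromatography from the dibromo dimer, the tetramer and recovered 6. A yield of 20–25 % is a realistic ceiling.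

Fallback: a defined stepwise assembly without chain statistics. It sets out from 7 (made from 3 with NBS as above, but isolated) and from 2. Coupling 7 with 2 (1.1 equiv; Yb(OTf)3, CH2Cl2, rt) cannot oligomerise, since 7 has no free C8 and 2 has no leaving group. It gives the bromo-capped dimer [8-bromo-tetra-O-benzylepicatechin]-(4β→8)-[tetra-O-benzylepicatechin] F1. Oxidation of F1 with DDQ and 2-ethoxyethanol at the only unhindered benzylic CH2 (C4 of the lower unit) then gives 8 as an isolated compound, where the fallback comes back to the route. 8 is coupled with excess 6 (Yb(OTf)3) to give 9.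

**Step 2.** The free 3-OH and the product's remaining C4–H invite over-oxidation (3-ketone, 4-ketone) and ether-linked dimers.

Fallback: oxidise with the cation held by a neighbouring group. It sets out from 2, which is acetylated (Ac2O, pyridine, DMAP) to 3-O-acetyl-5,7,3',4'-tetra-O-benzylepicatechin F2. DDQ and 2-ethoxyethanol then give, through a 3,4-acetoxonium ion, 3-O-acetyl-4β-(2-ethoxyethoxy)-5,7,3',4'-tetra-O-benzylepicatechin F3. Methanolysis (catalytic K2CO3, MeOH/THF) returns to the route at 3.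

**Step 6.** Fourteen hydrogenolyses on one molecule can stall at the hindered aryl bromides or at partly benzylated stages, and the free trimer is sensitive to acid, base and air.

Fallback: separate the two tasks. It sets out from 9, which is treated with n-BuLi (6 equiv, THF, −78 °C; three alkoxides, two bromine–lithium exchanges) and quenched with water. This gives the bromine-free dodeca-O-benzyl-arecatannin B1 F4. Base-free hydrogenolysis of F4 (H2, Pd(OH)2/C, THF/MeOH/H2O) returns to the route at 10.

## Further compounds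

F1 | step 5 | [8-bromo-tetra-O-benzylepicatechin]-(4β→8)-[tetra-O-benzylepicatechin], both 3-OH free | c1(OCc9ccccc9)cc(OCc9ccccc9)c2c(c1Br)O[C@H](c3ccc(OCc9ccccc9)c(OCc9ccccc9)c3)[C@H](O)[C@H]2c1c(OCc9ccccc9)cc(OCc9ccccc9)c2c1O[C@H](c3ccc(OCc9ccccc9)c(OCc9ccccc9)c3)[C@H](O)C2

F2 | step 2 | 3-O-acetyl-5,7,3',4'-tetra-O-benzylepicatechin | c1(OCc9ccccc9)cc(OCc9ccccc9)c2c(c1)O[C@H](c3ccc(OCc9ccccc9)c(OCc9ccccc9)c3)[C@H](OC(C)=O)C2

F3 | step 2 | 3-O-acetyl-4β-(2-ethoxyethoxy)-5,7,3',4'-tetra-O-benzylepicatechin | c1(OCc9ccccc9)cc(OCc9ccccc9)c2c(c1)O[C@H](c3ccc(OCc9ccccc9)c(OCc9ccccc9)c3)[C@H](OC(C)=O)[C@H]2OCCOCC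

F4 | step 6 | dodeca-O-benzyl-arecatannin B1, three 3-OH free, no bromine | c1(OCc9ccccc9)cc(OCc9ccccc9)c2c(c1)O[C@H](c3ccc(OCc9ccccc9)c(OCc9ccccc9)c3)[C@H](O)[C@H]2c1c(OCc9ccccc9)cc(OCc9ccccc9)c2c1O[C@H](c3ccc(OCc9ccccc9)c(OCc9ccccc9)c3)[C@H](O)[C@H]2c1c(OCc9ccccc9)cc2c(c1OCc9ccccc9)C[C@H](O)[C@@H](c3ccc(OCc9ccccc9)c(OCc9ccccc9)c3)O2
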